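Labdane numbering is used. Ring A is opened across C1–C2 and across the ring-fusion bond C5–C10, which unravels both rings to an acyclic chain. The key step is an intramolecular Diels–Alder reaction of a 2-silyloxy diene (C2=C3–C4=C5) with a 2-substituted acrolein (C1=C10; its formyl group becomes the C20 methyl), tethered through C6–C9 with the Z C7=C8 alkene and the C9 stereocentre in place. It exploits that C10 is quaternary, that C1 is an unsubstituted CH2 and that rings A and B share C5–C10: one cycloaddition closes both rings and sets C5 and C10 from C9. The geraniol-derived side chain is carried intact.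

Key step: step 9

Remark: the (1S,4S) enantiomer of the diene ligand in step 7 is an assumption about the sense of induction; the enantiomer that delivers the alkenyl group to the Re face of C3 of enal 5 is the one to be used.
Remark: compounds 4, 6, 7, 10 and 21 are taken as commercially available; labdane locants (C1–C20) are also used for the corresponding atoms of the acyclic precursors.

Step 1
Reactants: 1 geranyl acetate
Product: 3 (4E)-6-acetoxy-4-methylhex-4-enal, via 6,7-epoxygeranyl acetate 2 (not isolated)
Conditions: mCPBA, CH2Cl2, 0 °C; then H5IO6, THF/H2O, 0 °C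
Reagents that add atoms: 3-chloroperoxybenzoic acid (mCPBA), OOC(=O)c1cccc(Cl)c1
Why: The remote, electron-rich 6,7-alkene is epoxidised faster than the 2,3-alkene deactivated by the allylic acetate (Prilezhaev epoxidation), and aqueous periodic acid cleaves the epoxide to the aldehyde and acetone (Malaprade-type cleavage).

Step 2
Reactants: 3 (4E)-6-acetoxy-4-methylhex-4-enal; 4 (triphenylphosphoranylidene)acetaldehyde
Product: 5 (2E,6E)-8-acetoxy-6-methylocta-2,6-dienal
Conditions: 4 (1.05 equiv), toluene, 80 °C
Reagents that add atoms: none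
Why: Wittig reaction of the formyl-stabilised ylide with the unhindered aldehyde should give the E-enal, a single equivalent of ylide limiting further homologation.

Step 3
Reactants: 6 3-[(tert-butyldimethylsilyl)oxy]propanal; 7 ethyltriphenylphosphonium iodide
Product: 8 (Z)-tert-butyl[(4-iodopent-3-en-1-yl)oxy]dimethylsilane
Conditions: 7, n-BuLi, THF, 0 °C→rt; I2, −78 °C; NaN(SiMe3)2, −20 °C; then 6, −78 °C→rt
Reagents that add atoms: iodine, [I][I]
Why: Stork–Zhao olefination: the α-iodo ylide made in situ reacts through the kinetically favoured cis-oxaphosphetane to give the Z-2-iodoalkene (iodine cis to the chain), which fixes the ring-B C7=C8 geometry.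

Step 4
Reactants: 8 (Z)-tert-butyl[(4-iodopent-3-en-1-yl)oxy]dimethylsilane
Product: 9 (Z)-4-iodopent-3-en-1-ol
Conditions: CSA (cat.), MeOH, 0 °C→rt
Reagents that add atoms: none
Why: Acid-catalysed methanolysis removes the primary silyl ether without touching the vinyl iodide.

Step 5
Reactants: 9 (Z)-4-iodopent-3-en-1-ol; 10 3-(triphenylphosphoranylidene)butan-2-one
Product: 12 (3E,6Z)-7-iodo-3-methylocta-3,6-dien-2-one, via (Z)-4-iodopent-3-enal 11 (not isolated)
Conditions: DMP, pyridine, CH2Cl2, 0 °C; then 10, 0 °C→rt
Reagents that add atoms: none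
Why: Dess–Martin oxidation gives the isomerisation-prone β,γ-unsaturated aldehyde, which is trapped in the same flask by the acyl-stabilised ylide in an E-selective Wittig reaction to the trisubstituted enone.

Step 6
Reactants: 12 (3E,6Z)-7-iodo-3-methylocta-3,6-dien-2-one
Product: 13 (3E,6E)-3-methyl-7-(4,4,5,5-tetramethyl-1,3,2-dioxaborolan-2-yl)octa-3,6-dien-2-one
Conditions: B2pin2, PdCl2(PPh3)2 (3 mol%), PPh3, KOPh, toluene, 50 °C
Reagents that add atoms: bis(pinacolato)diboron, CC1(C)OB(OC1(C)C)B1OC(C)(C)C(C)(C)O1
Why: Palladium-catalysed Miyaura borylation of the alkenyl iodide with the mild base KOPh proceeds with retention of alkene geometry (boron cis to the chain) and should tolerate the enone.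

Step 7
Reactants: 5 (2E,6E)-8-acetoxy-6-methylocta-2,6-dienal; 13 (3E,6E)-3-methyl-7-(4,4,5,5-tetramethyl-1,3,2-dioxaborolan-2-yl)octa-3,6-dien-2-one
Product: 14 (3R,4Z,7E)-3-[(3E)-5-acetoxy-3-methylpent-3-en-1-yl]-4,8-dimethyl-9-oxodeca-4,7-dienal
Conditions: [RhCl(C2H4)2]2 (2.5 mol%), (1S,4S)-2,5-diphenylbicyclo[2.2.2]octa-2,5-diene (5.5 mol%), KOH (10 mol%), dioxane/H2O (10:1), 30 °C
Reagents that add atoms: none
Why: Hayashi–Miyaura-type asymmetric 1,4-addition: transmetalation gives an alkenyl complex of monovalent rhodium that inserts the enal (far more reactive than the α-methyl enone of 13), the chiral diene ligand favouring 1,4- over 1,2-addition and directing the alkenyl group to the Re face of C3, which sets the C9 stereocentre (3R in 14).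

Step 8
Reactants: 14 (3R,4Z,7E)-3-[(3E)-5-acetoxy-3-methylpent-3-en-1-yl]-4,8-dimethyl-9-oxodeca-4,7-dienal
Product: 15 (3S,4Z,7E)-3-[(3E)-5-acetoxy-3-methylpent-3-en-1-yl]-4,8-dimethyl-2-methylidene-9-oxodeca-4,7-dienal
Conditions: aq. CH2O (37%), pyrrolidine (10 mol%), EtCO2H (10 mol%), i-PrOH, 45 °C
Reagents that add atoms: formaldehyde, C=O
Why: Amine-catalysed α-methylenation (enamine Mannich reaction with formaldehyde, then elimination of the amine) is selective for the aldehyde over the methyl ketone and does not touch the β-stereocentre (the descriptor changes only by priority).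

Step 9
Reactants: 15 (3S,4Z,7E)-3-[(3E)-5-acetoxy-3-methylpent-3-en-1-yl]-4,8-dimethyl-2-methylidene-9-oxodeca-4,7-dienal
Product: 17 15-acetoxy-3-(tert-butyldimethylsilyloxy)-19-norlabda-3,7,13E-trien-20-al (5α-H, 9α-H, 10β-CHO), via silyloxy triene 16 (not isolated)
Conditions: TBSOTf (1.2 equiv), Et3N (3 equiv), CH2Cl2, −78→0 °C; then toluene (0.01 M), BHT, 80 °C
Reagents that add atoms: tert-butyldimethylsilyl trifluoromethanesulfonate, CC(C)(C)[Si](C)(C)OS(=O)(=O)C(F)(F)F
Why: Soft enolisation of the methyl ketone at its methyl group (the enal is not enolised under these conditions) gives the 2-silyloxy diene C2=C3(OTBS)–C4(Me)=C5, which adds thermally to the tethered 2-substituted acrolein C1=C10 in a concerted, asynchronous normal-demand [4+2] cycloaddition that forms C1–C2 and C5–C10. The closest known reaction type is the type 1 intramolecular Diels–Alder reaction of 1,3,9-decatrienes that carry a silyloxy diene and an enal, as used for decalin terpenoids. Ring A is closed as the six-membered cycloadduct ring, and ring B as the six-membered ring spanned by the four-atom tether C6–C9, whose Z C7=C8 alkene pre-organises the chain. C10 and C5 are set relative to each other by the transition state with the formyl group endo and the tether exo (anti), which gives the trans ring fusion and is reinforced by the C4 methyl group that would clash with the tether in the syn alternative. The π-face is controlled by C9: its hydrogen eclipses the C10=C1 bond (minimal allylic strain) and the side chain lies anti to the forming C5–C10 bond, so C11 and the formyl carbon C20 end up cis. The step needs regioselectivity (enforced by the tether and matched electronically, nucleophilic C2 meeting electrophilic C1), endo and facial selectivity as described, and enolisation at the methyl group instead of at C6, which low temperature and excess Et3N should secure.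

Step 10
Reactants: 17 15-acetoxy-3-(tert-butyldimethylsilyloxy)-19-norlabda-3,7,13E-trien-20-al
Product: 18 15-acetoxy-3-oxolabda-7,13E-dien-20-al
Conditions: BnMe3NF (anhydrous), MeI (5 equiv), 4 Å MS, THF, 0 °C→rt
Reagents that add atoms: iodomethane, IC
Why: Fluoride cleaves the Si–O bond to the regiodefined tetrasubstituted enolate, which is C-methylated at C4 by MeI (regiospecific alkylation of a silyl enol ether), creating the gem-dimethyl carbon next to a formyl group that cannot enolise.

Step 11
Reactants: 18 15-acetoxy-3-oxolabda-7,13E-dien-20-al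
Product: 20 (5S,9S,10S)-labda-7,13E-dien-15-ol, via bis-hydrazone 19 (not isolated)
Conditions: N2H4·H2O, KOH, diethylene glycol, 130 °C, then distil to 200 °C
Reagents that add atoms: none
Why: Wolff–Kishner reduction (Huang-Minlon modification) converts the C3 ketone to CH2 and the C20 aldehyde to the angular methyl group through their hydrazones while KOH saponifies the acetate; the isolated trisubstituted alkenes and the non-epimerisable stereocentres C5, C9 and C10 should be unaffected.

Step 12
Reactants: 20 (5S,9S,10S)-labda-7,13E-dien-15-ol; 21 Meldrum's acid (2,2-dimethyl-1,3-dioxane-4,6-dione)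
Product: 22 (5S,9S,10S)-labda-7,13E-dien-15-yl hydrogen malonate (CNP0279336.1)
Conditions: 21 (1.2 equiv), toluene, 100 °C
Reagents that add atoms: none
Why: Thermal acylation of the allylic alcohol by Meldrum's acid (ring opening with loss of acetone) gives the malonic acid half ester directly, without a protecting group on the acid.

Compound list
1 | geranyl acetate | CC(C)=CCC/C(C)=C/COC(C)=O | starting material
2 | 6,7-epoxygeranyl acetate (racemic epoxide, not isolated) | CC1(C)OC1CC/C(C)=C/COC(C)=O | intermediate
3 | (4E)-6-acetoxy-4-methylhex-4-enal | O=CCC/C(C)=C/COC(C)=O | intermediate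
4 | (triphenylphosphoranylidene)acetaldehyde | O=CC=P(c1ccccc1)(c1ccccc1)c1ccccc1 | starting material
5 | (2E,6E)-8-acetoxy-6-methylocta-2,6-dienal | O=C/C=C/CC/C(C)=C/COC(C)=O | intermediate
6 | 3-[(tert-butyldimethylsilyl)oxy]propanal | O=CCCO[Si](C)(C)C(C)(C)C | starting material
7 | ethyltriphenylphosphonium iodide | CC[P+](c1ccccc1)(c1ccccc1)c1ccccc1.[I-] | starting material
8 | (Z)-tert-butyl[(4-iodopent-3-en-1-yl)oxy]dimethylsilane | C/C(I)=C/CCO[Si](C)(C)C(C)(C)C | intermediate
9 | (Z)-4-iodopent-3-en-1-ol | C/C(I)=C/CCO | intermediate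
10 | 3-(triphenylphosphoranylidene)butan-2-one | CC(=O)C(C)=P(c1ccccc1)(c1ccccc1)c1ccccc1 | starting material
11 | (Z)-4-iodopent-3-enal (not isolated) | C/C(I)=C/CC=O | intermediate
12 | (3E,6Z)-7-iodo-3-methylocta-3,6-dien-2-one | CC(=O)/C(C)=C/C/C=C(/C)I | intermediate
13 | (3E,6E)-3-methyl-7-(4,4,5,5-tetramethyl-1,3,2-dioxaborolan-2-yl)octa-3,6-dien-2-one | CC(=O)/C(C)=C/C/C=C(/C)B1OC(C)(C)C(C)(C)O1 | intermediate
14 | (3R,4Z,7E)-3-[(3E)-5-acetoxy-3-methylpent-3-en-1-yl]-4,8-dimethyl-9-oxodeca-4,7-dienal | O=CC[C@H](/C(C)=C\C/C=C(C)/C(C)=O)CC/C(C)=C/COC(C)=O | intermediate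
15 | (3S,4Z,7E)-3-[(3E)-5-acetoxy-3-methylpent-3-en-1-yl]-4,8-dimethyl-2-methylidene-9-oxodeca-4,7-dienal | O=CC(=C)[C@H](/C(C)=C\C/C=C(C)/C(C)=O)CC/C(C)=C/COC(C)=O | intermediate
16 | (3S,4Z,7E)-3-[(3E)-5-acetoxy-3-methylpent-3-en-1-yl]-9-(tert-butyldimethylsilyloxy)-4,8-dimethyl-2-methylidenedeca-4,7,9-trienal (not isolated) | O=CC(=C)[C@H](/C(C)=C\C/C=C(C)/C(=C)O[Si](C)(C)C(C)(C)C)CC/C(C)=C/COC(C)=O | intermediate
17 | 15-acetoxy-3-(tert-butyldimethylsilyloxy)-19-norlabda-3,7,13E-trien-20-al (5α-H, 9α-H, 10β-CHO) | CC1=CC[C@H]2C(C)=C(O[Si](C)(C)C(C)(C)C)CC[C@]2(C=O)[C@H]1CC/C(C)=C/COC(C)=O | intermediate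
18 | 15-acetoxy-3-oxolabda-7,13E-dien-20-al | CC1=CC[C@H]2C(C)(C)C(=O)CC[C@]2(C=O)[C@H]1CC/C(C)=C/COC(C)=O | intermediate
19 | bis-hydrazone of 15-hydroxy-3-oxolabda-7,13E-dien-20-al (not isolated) | CC1=CC[C@H]2C(C)(C)C(=NN)CC[C@]2(C=NN)[C@H]1CC/C(C)=C/CO | intermediate
20 | (5S,9S,10S)-labda-7,13E-dien-15-ol | CC1=CC[C@H]2C(C)(C)CCC[C@]2(C)[C@H]1CC/C(C)=C/CO | intermediate
21 | Meldrum's acid | CC1(C)OC(=O)CC(=O)O1 | starting material
22 | (5S,9S,10S)-labda-7,13E-dien-15-yl hydrogen malonate (CNP0279336.1) | CC1=CC[C@H]2C(C)(C)CCC[C@]2(C)[C@H]1CC/C(C)=C/COC(=O)CC(=O)O | target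

Total step count: 12
Longest linear sequence: 10 steps (steps 3 to 12, from 6 to 22)

Steps most likely to fail

Step 9. The enol silylation may deprotonate toward the doubly allylic C6 instead of the methyl group, the silyl triflate may trigger Mukaiyama-type oligomerisation with the enal before the cycloaddition, and endo or facial selectivity may erode at 80 °C. The fallback sets out from 15 and comes back at 17, and generates the diene by enamine formation instead of silylation. Compound 15 would be condensed with pyrrolidine (4 Å MS, toluene, room temperature) to the 2-(pyrrolidin-1-yl) triene F1, whose cycloaddition should give the enamine cycloadduct F2. Hydrolysis with aqueous acetic acid would give 15-acetoxy-3-oxo-19-norlabda-7,13E-dien-20-al F3 as a mixture of C4 epimers. Silylation under equilibrating conditions (TBSCl, NaI, Et3N, MeCN, 50 °C) should then return the more substituted silyl enol ether 17.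

Step 7. Competing 1,2-addition to the aldehyde, protodeboronation of the hindered alkenylboronate, or weak facial discrimination on a purely aliphatic enal may occur. The fallback sets out from 13 (with 5) and comes back at 14, and replaces the rhodium alkenyl by iminium organocatalysis. Compound 13 would be converted with KHF2 (MeOH/H2O) into potassium [(2E,5E)-6-methyl-7-oxoocta-2,5-dien-2-yl]trifluoroborate F4. Conjugate alkenylation of 5 with F4 under a chiral 5-benzyl-2-tert-butyl-3-methylimidazolidin-4-one hydrochloride catalyst (enantiomer chosen for Re-face attack; HF, DME, −20 °C) should give 14; only the enal is activated, so the enone stays a spectator.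

Step 10. O-methylation of the hindered enolate, proton transfer followed by methylation at C2, or aldol capture of the naked enolate by the aldehyde may compete. The fallback sets out from 17 and comes back at 18, and avoids an enolate altogether. Simmons–Smith cyclopropanation of the electron-rich enol ether (Et2Zn, CH2I2, CH2Cl2, 0 °C) would give the 3-silyloxy-3,4-methano cyclopropane F5. Acid-mediated ring opening at the unsubstituted cyclopropane carbon (HCl cat., MeOH/THF, 0 °C) should then deliver the second C4 methyl group together with the C3 ketone of 18.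

Further compounds
F1 | step 9 | (3S,4Z,7E)-3-[(3E)-5-acetoxy-3-methylpent-3-en-1-yl]-4,8-dimethyl-2-methylidene-9-(pyrrolidin-1-yl)deca-4,7,9-trienal (not isolated) | O=CC(=C)[C@H](/C(C)=C\C/C=C(C)/C(=C)N1CCCC1)CC/C(C)=C/COC(C)=O
F2 | step 9 | 15-acetoxy-3-(pyrrolidin-1-yl)-19-norlabda-3,7,13E-trien-20-al (not isolated) | CC1=CC[C@H]2C(C)=C(N3CCCC3)CC[C@]2(C=O)[C@H]1CC/C(C)=C/COC(C)=O
F3 | step 9 | 15-acetoxy-3-oxo-19-norlabda-7,13E-dien-20-al (C4 epimers) | CC1=CC[C@H]2C(C)C(=O)CC[C@]2(C=O)[C@H]1CC/C(C)=C/COC(C)=O
F4 | step 7 | potassium [(2E,5E)-6-methyl-7-oxoocta-2,5-dien-2-yl]trifluoroborate | CC(=O)/C(C)=C/C/C=C(/C)[B-](F)(F)F.[K+]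
F5 | step 10 | 15-acetoxy-3-(tert-butyldimethylsilyloxy)-3,4-methano-19-norlabda-7,13E-dien-20-al (either cyclopropane face) | CC1=CC[C@H]2C3(C)CC3(O[Si](C)(C)C(C)(C)C)CC[C@]2(C=O)[C@H]1CC/C(C)=C/COC(C)=O
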